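**Retrosynthetic overview**
1. The CH2OH group and the (E)-trisubstituted olefin are released last from bis-allylic alcohol 23 by a [3,3]-sigmatropic 1,3-transposition of its allyl perrhenate, which also completes the conjugated trienolide.
2. 23 comes from a Nozaki–Hiyama–Kishi union of 2-triflyloxy-1-alkene 17 with dienal-butenolide 21 (butenolide ring bought as 4-bromofuran-2(5H)-one).
3. 17 comes from methyl ketone 15, made by B-alkyl Suzuki coupling on the hindered ring-B enol triflate 11 (sets the tetrasubstituted ring olefin and the bond to the side chain).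
4. 11 comes from cis-decalone 9; ring A is closed onto ring B by a vinylsilane-terminated cation–olefin cyclisation that turns the isopropenyl group into the gem-dimethyl carbon.
5. Ring B and the ring-fusion CH are (S)-carvone; the quaternary carbon is set by methylation anti to isopropenyl. Ring order: B (bought), then A (step 4); butenolide bought.

Assumption: the target is taken exactly as drawn, i.e. the cis-fused (4aR,8aS) bicycle (angular CH3 and ring-fusion H on the same face), which is why a trans-fused labdane such as sclareol is not used; reagents 2, 12, 18 and 19 are taken as catalogue items.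
Shorthand used in names: "Oct" = (4aR,8aS)-2,5,5,8a-tetramethyl-3,4,4a,5,6,7,8,8a-octahydronaphthalen-1-yl (cis-fused).

**Step 1**
Reactants: 1 (S)-(+)-carvone; 2 3-bromo-1-(trimethylsilyl)prop-1-yne
Product: 4 (5S)-2-methyl-5-(prop-1-en-2-yl)-6-[3-(trimethylsilyl)prop-2-yn-1-yl]cyclohex-2-en-1-one (C6 epimers), via lithium dienolate 3 (not isolated)
Conditions: LDA (1.05 eq), THF, −78 °C; then 2, −78 → −20 °C
Reagents that add atoms: none
Why: Kinetic α′-deprotonation of the enone and SN2 enolate alkylation by the propargylic bromide; the new C6 centre is a mixture that is erased in step 2.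

**Step 2**
Reactants: 4
Product: 6 (5R,6S)-2,6-dimethyl-5-(prop-1-en-2-yl)-6-[3-(trimethylsilyl)prop-2-yn-1-yl]cyclohex-2-en-1-one, via lithium dienolate 5 (not isolated)
Conditions: LDA (1.2 eq), THF, −78 °C; MeI (3 eq), DMPU, −78 → 0 °C
Reagents that add atoms: iodomethane, CI
Why: Second α′-enolate alkylation; MeI attacks the planar dienolate anti to the neighbouring isopropenyl group (1,2-induction from the purchased centre), so CH3 ends trans and the propargyl arm cis to isopropenyl, fixing the quaternary carbon.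

**Step 3**
Reactants: 6
Product: 7 (5R,6S)-2,6-dimethyl-5-(prop-1-en-2-yl)-6-[(2Z)-3-(trimethylsilyl)prop-2-en-1-yl]cyclohex-2-en-1-one
Conditions: H2 (1 atm, stop at 1 eq), Lindlar catalyst, quinoline, hexane–EtOAc, rt
Reagents that add atoms: none
Why: Lindlar syn-semihydrogenation of the silylalkyne gives the (Z)-vinylsilane, the geometry that places silicon pseudo-axial in the ring-closing transition state; the isolated alkene and the enone are left alone.

**Step 4**
Reactants: 7
Product: 8 (4aR,8aS)-2,5,5,8a-tetramethyl-4a,5,8,8a-tetrahydronaphthalen-1(4H)-one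
Conditions: CF3CO2H, CH2Cl2, 0 °C
Reagents that add atoms: none
Why: Markovnikov protonation of isopropenyl gives a tertiary cation that is trapped 6-endo at the silicon-bearing carbon of the cis-disposed vinylsilane, and the β-silyl cation loses silicon (vinylsilane-terminated cation–olefin cyclisation); the two arms are cis on ring B, so the fusion is cis and no stereocentre is touched.

**Step 5**
Reactants: 8
Product: 9 (4aR,8aS)-2,5,5,8a-tetramethyloctahydronaphthalen-1(2H)-one (C2 epimers)
Conditions: H2 (1 atm), 10% Pd/C, EtOAc, rt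
Reagents that add atoms: none
Why: Heterogeneous hydrogenation saturates the disubstituted ring-A alkene and the enone C=C but not the hindered ketone; the new C2 centre is destroyed in step 6.

**Step 6**
Reactants: 9
Product: 11 Oct trifluoromethanesulfonate, via lithium enolate 10 (not isolated)
Conditions: LDA (1.3 eq), THF, −78 → 0 °C; PhNTf2, 0 °C → rt
Reagents that add atoms: N-phenylbis(trifluoromethanesulfonimide), O=S(=O)(N(c1ccccc1)S(=O)(=O)C(F)(F)F)C(F)(F)F
Why: The ketone has a single α-hydrogen, so enolisation and O-triflation give only the tetrasubstituted enol triflate (same substitution pattern as the well-behaved 2,6,6-trimethylcyclohexenyl triflate).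

**Step 7**
Reactants: 11; 12 2-methyl-2-vinyl-1,3-dioxolane
Product: 15 4-(Oct)butan-2-one, via alkylborane 13 (not isolated), via ketal 14 (not isolated)
Conditions: 12, 9-BBN-H, THF, 0 °C → rt; then 11, PdCl2(dppf) (10 mol%), AsPh3, 3 M aq K3PO4, DMF, 60 °C; then 1 M HCl, THF, rt
Reagents that add atoms: water, O
Why: Anti-Markovnikov hydroboration followed by B-alkyl Suzuki–Miyaura coupling joins the side chain to the ring sp2 carbon with the olefin already in place, and the acidic work-up unmasks the methyl ketone.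

**Step 8**
Reactants: 15
Product: 17 4-(Oct)but-1-en-2-yl trifluoromethanesulfonate, via lithium enolate 16 (not isolated)
Conditions: LDA (1.1 eq), THF, −78 °C; PhNTf2, −78 → 0 °C
Reagents that add atoms: N-phenylbis(trifluoromethanesulfonimide), O=S(=O)(N(c1ccccc1)S(=O)(=O)C(F)(F)F)C(F)(F)F
Why: Kinetic deprotonation of the methyl ketone on the CH3 side and O-triflation give the 1,1-disubstituted enol triflate.

**Step 9**
Reactants: 18 4-bromofuran-2(5H)-one; 19 2-[(1E)-3,3-diethoxyprop-1-en-1-yl]-4,4,5,5-tetramethyl-1,3,2-dioxaborolane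
Product: 21 (2E)-3-(5-oxo-2,5-dihydrofuran-3-yl)prop-2-enal, via diethyl acetal 20 (not isolated)
Conditions: PdCl2(PPh3)2 (5 mol%), KF, THF–H2O, 60 °C; then 1 M HCl, THF, rt
Reagents that add atoms: water, O
Why: Suzuki–Miyaura coupling of the vinylogous acyl bromide proceeds with retention of the (E)-alkenyl geometry, and mild acid hydrolyses the acetal to the enal.

**Step 10**
Reactants: 17; 21
Product: 23 4-[(1E)-3-hydroxy-4-methylidene-6-(Oct)hex-1-en-1-yl]furan-2(5H)-one (both carbinol epimers), via alkenylchromium species 22 (not isolated)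
Conditions: CrCl2 (4 eq), NiCl2 (2 mol%), DMF, rt; 21 (1.5 eq)
Reagents that add atoms: none
Why: Nozaki–Hiyama–Kishi coupling; the alkenylchromium adds 1,2 to the aldehyde and ignores the lactone and its acidic CH2, and the carbinol centre (mixture) is erased in step 11.

**Step 11**
Reactants: 23
Product: 26 4-[(1E,3E)-4-(hydroxymethyl)-6-(Oct)hexa-1,3-dien-1-yl]furan-2(5H)-one (target), via secondary allyl perrhenate 24 (not isolated), via primary allyl perrhenate 25 (not isolated)
Conditions: Ph3SiOReO3 (5 mol%), Et2O, −50 → −20 °C; Et3N quench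
Reagents that add atoms: none
Why: Osborn–Grubbs 1,3-transposition, a [3,3]-sigmatropic shift of the allyl perrhenate toward the terminal methylene, forms the C–O bond of the primary alcohol and the fully conjugated trienolide; the chair transition state with the dienyl group equatorial puts that group trans to CH2O, i.e. the (E)-trisubstituted olefin, and removes the carbinol stereocentre.

**Compound list**
1 | (S)-(+)-carvone | CC(=C)[C@H]1CC=C(C)C(=O)C1 | starting material
2 | 3-bromo-1-(trimethylsilyl)prop-1-yne | C[Si](C)(C)C#CCBr | starting material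
3 | lithium dienolate of 1 | CC(=C)[C@H]1CC=C(C)C(O[Li])=C1 | intermediate
4 | (5S)-2-methyl-5-(prop-1-en-2-yl)-6-[3-(trimethylsilyl)prop-2-yn-1-yl]cyclohex-2-en-1-one (C6 epimers) | CC(=C)[C@H]1CC=C(C)C(=O)C1CC#C[Si](C)(C)C | intermediate
5 | lithium dienolate of 4 | CC(=C)[C@H]1CC=C(C)C(O[Li])=C1CC#C[Si](C)(C)C | intermediate
6 | (5R,6S)-2,6-dimethyl-5-(prop-1-en-2-yl)-6-[3-(trimethylsilyl)prop-2-yn-1-yl]cyclohex-2-en-1-one | CC(=C)[C@H]1CC=C(C)C(=O)[C@@]1(C)CC#C[Si](C)(C)C | intermediate
7 | (5R,6S)-2,6-dimethyl-5-(prop-1-en-2-yl)-6-[(2Z)-3-(trimethylsilyl)prop-2-en-1-yl]cyclohex-2-en-1-one | CC(=C)[C@H]1CC=C(C)C(=O)[C@@]1(C)C/C=C\[Si](C)(C)C | intermediate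
8 | (4aR,8aS)-2,5,5,8a-tetramethyl-4a,5,8,8a-tetrahydronaphthalen-1(4H)-one | O=C1[C@@]2(C)CC=CC(C)(C)[C@H]2CC=C1C | intermediate
9 | (4aR,8aS)-2,5,5,8a-tetramethyloctahydronaphthalen-1(2H)-one (C2 epimers) | O=C1[C@@]2(C)CCCC(C)(C)[C@H]2CCC1C | intermediate
10 | lithium enolate of 9 | CC1=C(O[Li])[C@@]2(C)CCCC(C)(C)[C@H]2CC1 | intermediate
11 | (4aR,8aS)-2,5,5,8a-tetramethyl-3,4,4a,5,6,7,8,8a-octahydronaphthalen-1-yl trifluoromethanesulfonate | CC1=C(OS(=O)(=O)C(F)(F)F)[C@@]2(C)CCCC(C)(C)[C@H]2CC1 | intermediate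
12 | 2-methyl-2-vinyl-1,3-dioxolane | C=CC1(C)OCCO1 | starting material
13 | 9-[2-(2-methyl-1,3-dioxolan-2-yl)ethyl]-9-borabicyclo[3.3.1]nonane | CC1(CCB2C3CCCC2CCC3)OCCO1 | intermediate
14 | 2-methyl-2-[2-(Oct)ethyl]-1,3-dioxolane | CC1=C(CCC3(C)OCCO3)[C@@]2(C)CCCC(C)(C)[C@H]2CC1 | intermediate
15 | 4-(Oct)butan-2-one | CC1=C(CCC(C)=O)[C@@]2(C)CCCC(C)(C)[C@H]2CC1 | intermediate
16 | lithium enolate of 15 (terminal) | CC1=C(CCC(=C)O[Li])[C@@]2(C)CCCC(C)(C)[C@H]2CC1 | intermediate
17 | 4-(Oct)but-1-en-2-yl trifluoromethanesulfonate | CC1=C(CCC(=C)OS(=O)(=O)C(F)(F)F)[C@@]2(C)CCCC(C)(C)[C@H]2CC1 | intermediate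
18 | 4-bromofuran-2(5H)-one | O=C1C=C(Br)CO1 | starting material
19 | 2-[(1E)-3,3-diethoxyprop-1-en-1-yl]-4,4,5,5-tetramethyl-1,3,2-dioxaborolane | CCOC(OCC)/C=C/B1OC(C)(C)C(C)(C)O1 | starting material
20 | 4-[(1E)-3,3-diethoxyprop-1-en-1-yl]furan-2(5H)-one | CCOC(OCC)/C=C/C1=CC(=O)OC1 | intermediate
21 | (2E)-3-(5-oxo-2,5-dihydrofuran-3-yl)prop-2-enal | O=C/C=C/C1=CC(=O)OC1 | intermediate
22 | [4-(Oct)but-1-en-2-yl]chromium(III) dichloride | CC1=C(CCC(=C)[Cr](Cl)Cl)[C@@]2(C)CCCC(C)(C)[C@H]2CC1 | intermediate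
23 | 4-[(1E)-3-hydroxy-4-methylidene-6-(Oct)hex-1-en-1-yl]furan-2(5H)-one (carbinol epimers) | CC1=C(CCC(=C)C(O)/C=C/C3=CC(=O)OC3)[C@@]2(C)CCCC(C)(C)[C@H]2CC1 | intermediate
24 | secondary allyl perrhenate of 23 | CC1=C(CCC(=C)C(O[Re](=O)(=O)=O)/C=C/C3=CC(=O)OC3)[C@@]2(C)CCCC(C)(C)[C@H]2CC1 | intermediate
25 | primary allyl perrhenate of 26 | CC1=C(CC/C(=C\C=C\C3=CC(=O)OC3)CO[Re](=O)(=O)=O)[C@@]2(C)CCCC(C)(C)[C@H]2CC1 | intermediate
26 | 4-[(1E,3E)-4-(hydroxymethyl)-6-[(4aR,8aS)-2,5,5,8a-tetramethyl-3,4,4a,5,6,7,8,8a-octahydronaphthalen-1-yl]hexa-1,3-dien-1-yl]furan-2(5H)-one | CC1=C(CC/C(=C\C=C\C2=CC(=O)OC2)CO)[C@@]2(C)CCCC(C)(C)[C@H]2CC1 | target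

**Step count and risks**
Total steps: 11. Longest linear sequence: 10 (steps 1–8, 10, 11; step 9 is the side branch).

The three steps most likely to fail:

Step 4 (cationic ring closure). The tertiary cation can lose the ring-fusion proton to give the isopropylidene isomer, which would scramble that centre and allow trans-fused product, and the vinylsilane can be protodesilylated. The fallback sets out from 7 and comes back at 8. Dry HCl in CH2Cl2 at −78 °C is added across the isopropenyl group to give the tertiary chloride (5S,6S)-5-(2-chloropropan-2-yl)-2,6-dimethyl-6-[(2Z)-3-(trimethylsilyl)prop-2-en-1-yl]cyclohex-2-en-1-one F1. SnCl4 at −78 °C then ionises F1 irreversibly with no Brønsted acid–base equilibrium, so ring closure onto the vinylsilane outruns elimination and gives 8.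

Step 10 (Ni/Cr coupling). CrCl2 may reduce or pinacol-couple the electron-poor dienal 21, which is also prone to polymerise. The fallback sets out from 17 and comes back at 23. The same Ni/Cr coupling is run on 17 with the robust (E)-3-(tributylstannyl)prop-2-enal, giving (1E)-4-methylidene-6-(Oct)-1-(tributylstannyl)hex-1-en-3-ol F2. The butenolide is then attached by Stille coupling of F2 with 18 (Pd2(dba)3, AsPh3, CuI, NMP, rt), which gives 23.

Step 11 ([3,3] transposition). The shift is reversible and the two geometries of the new trisubstituted olefin are close in energy, so the kinetic E preference of the chair transition state may erode. The fallback sets out from 23 and comes back at 26. Re2O7 (1 mol%, CH2Cl2, rt) is allowed to equilibrate 23 to the primary dienols, i.e. 26 mixed with 4-[(1E,3Z)-4-(hydroxymethyl)-6-(Oct)hexa-1,3-dien-1-yl]furan-2(5H)-one F3. MnO2 oxidises the mixture, and a trace of I2 funnels the aldehydes to (2E,4E)-5-(5-oxo-2,5-dihydrofuran-3-yl)-2-[2-(Oct)ethyl]penta-2,4-dienal F4. F4 is the thermodynamic isomer of an α-branched enal and has the target geometry. Luche reduction (NaBH4, CeCl3·7H2O, MeOH, −78 °C) then returns 26 alone.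

**Further compounds**
F1 | step 4 | (5S,6S)-5-(2-chloropropan-2-yl)-2,6-dimethyl-6-[(2Z)-3-(trimethylsilyl)prop-2-en-1-yl]cyclohex-2-en-1-one | CC(C)(Cl)[C@H]1CC=C(C)C(=O)[C@@]1(C)C/C=C\[Si](C)(C)C
F2 | step 10 | (1E)-4-methylidene-6-[(4aR,8aS)-2,5,5,8a-tetramethyl-3,4,4a,5,6,7,8,8a-octahydronaphthalen-1-yl]-1-(tributylstannyl)hex-1-en-3-ol | CC1=C(CCC(=C)C(O)/C=C/[Sn](CCCC)(CCCC)CCCC)[C@@]2(C)CCCC(C)(C)[C@H]2CC1
F3 | step 11 | 4-[(1E,3Z)-4-(hydroxymethyl)-6-[(4aR,8aS)-2,5,5,8a-tetramethyl-3,4,4a,5,6,7,8,8a-octahydronaphthalen-1-yl]hexa-1,3-dien-1-yl]furan-2(5H)-one | CC1=C(CC/C(=C/C=C/C2=CC(=O)OC2)CO)[C@@]2(C)CCCC(C)(C)[C@H]2CC1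
F4 | step 11 | (2E,4E)-5-(5-oxo-2,5-dihydrofuran-3-yl)-2-{2-[(4aR,8aS)-2,5,5,8a-tetramethyl-3,4,4a,5,6,7,8,8a-octahydronaphthalen-1-yl]ethyl}penta-2,4-dienal | CC1=C(CC/C(=C\C=C\C2=CC(=O)OC2)C=O)[C@@]2(C)CCCC(C)(C)[C@H]2CC1
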